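**Plan**

- Atom labels follow 6H-isochromene numbering (C1, O2, C3, C4, C4a, C5, C6, C7, C8, C8a); ring A is the carbocycle, ring B the pyran.
- Cuts, in retrosynthetic order: the C7–O ester bond (linoleoyl chloride plus the tertiary ketol 9); the C6–C7 bond of ring A, read as an α-ketol made from a C6 aldehyde and a C7 ketone; C8a–C8 and C8–C7 by CO insertion between an enol triflate and a 1-ethoxyvinyl tin reagent; C4a=C5 by addition of a two-carbon acetal Grignard reagent to the C4 carbonyl of a 4-pyranone.
- Forward order: ring B is bought as allomaltol; C5–C6 are attached at C4a, then C8–C7–CH3 at C8a; ring A is closed by C6–C7 bond formation; the linoleate is attached last.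
- Enabling feature: in keto-aldehyde 8 the C6 formyl group sits on the exocyclic C4a=C5 alkene of a 4-ylidene-4H-pyran and C7 is the outer carbonyl of a pyruvoyl group on C8a. C6 and C7 are therefore held 1,6 across a planar frame, C7 is activated by C8=O, and C8 is deactivated as a vinylogous ester of O2.
- Stereochemistry: the only stereocentre, C7 (R), is created in the ring closure under control of a chiral triazolylidene carbene; the 9Z,12Z diene is bought in the acid chloride.

Key step: step 4

Remark on availability: allomaltol, the Grignard solution 3, stannane 6, linoleoyl chloride 10 and both antipodes of the triazolium salt are taken as catalogue chemicals.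
Remark on geometry: compounds 5, 7 and 8 are push–pull 4-ylidene-4H-pyrans whose exocyclic C4a=C5 bond is expected to be configurationally labile; they are drawn and named as the Z isomer that cyclises and may be handled as E/Z mixtures.
Assumption on the sense of induction: the (5aS,10bR) triazolium salt is assumed to direct attack on the Re face of C7; if the sense proves opposite, the (5aR,10bS) antipode is used.

**Route**

Step 1
Reactants: 1 allomaltol (5-hydroxy-2-methyl-4H-pyran-4-one)
Product: 2 6-methyl-4-oxo-4H-pyran-3-yl trifluoromethanesulfonate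
Conditions: Tf2O (1.1 equiv), pyridine (2 equiv), CH2Cl2, −20 → 0 °C
Reagents that add atoms: trifluoromethanesulfonic anhydride, O=S(=O)(OS(=O)(=O)C(F)(F)F)C(F)(F)F
Why: O-sulfonylation of the acidic enolic hydroxyl of the 3-hydroxy-4-pyranone should give the enol triflate that later serves as the handle for the C8a–C8 bond; no stereocentre is involved.

Step 2
Reactants: 2 6-methyl-4-oxo-4H-pyran-3-yl trifluoromethanesulfonate; 3 (1,3-dioxolan-2-ylmethyl)magnesium bromide
Product: 5 (4Z)-6-methyl-4-(2-oxoethylidene)-4H-pyran-3-yl trifluoromethanesulfonate, via carbinol adduct 4 (not isolated)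
Conditions: 3 (1.5 equiv), anhydrous CeCl3 (1.5 equiv), THF, −78 → 0 °C; then 1 M aqueous HCl, THF, 0 °C → rt
Reagents that add atoms: water, O
Why: 1,2-addition of the organocerium reagent formed from the Grignard reagent to the 4-pyranone carbonyl, then acid-induced ionisation of the bis-allylic carbinol to the pyrylium ion, loss of the exocyclic proton to the 4-alkylidene-4H-pyran and acetal hydrolysis, should give the push–pull aldehyde (the classical pyranone to 4-alkylpyrylium to anhydrobase sequence), with no geometry to control because the exocyclic alkene is stereolabile.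

Step 3
Reactants: 5 (4Z)-6-methyl-4-(2-oxoethylidene)-4H-pyran-3-yl trifluoromethanesulfonate; 6 tributyl(1-ethoxyvinyl)stannane
Product: 8 1-[(4Z)-6-methyl-4-(2-oxoethylidene)-4H-pyran-3-yl]propane-1,2-dione, via 2-ethoxy enone 7 (not isolated)
Conditions: Pd(PPh3)4 (5 mol%), LiCl (3 equiv), CO (3 atm), THF, 55 °C; then 1 M aqueous HCl, THF, rt
Reagents that add atoms: carbon monoxide, [C-]#[O+]; water, O
Why: A carbonylative Stille coupling of the enol triflate (oxidative addition to zerovalent palladium, CO insertion, transmetalation, reductive elimination) should give the 2-ethoxy enone, whose enol ether is hydrolysed by dilute acid to the methyl ketone, so the 1,2-diketone is unmasked without any oxidant.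

Step 4
Reactants: 8 1-[(4Z)-6-methyl-4-(2-oxoethylidene)-4H-pyran-3-yl]propane-1,2-dione
Product: 9 (7R)-7-hydroxy-3,7-dimethyl-6H-isochromene-6,8(7H)-dione
Conditions: (5aS,10bR)-2-(pentafluorophenyl)-5a,10b-dihydro-4H,6H-indeno[2,1-b][1,2,4]triazolo[4,3-d][1,4]oxazin-2-ium tetrafluoroborate (15 mol%), Et3N (15 mol%), toluene (0.02 M), 25 °C, argon
Reagents that add atoms: none
Why: Proposed new method: the free carbene adds to the C6 aldehyde, proton transfer gives the hydroxy-enamine (acyl anion equivalent) whose C6 is nucleophilic, C6 attacks the C7 ketone carbon of the pyruvoyl group, and collapse of the adduct releases the carbene and leaves the C6 ketone and the C7 tertiary alcohol. The closest known reaction type is the chiral-triazolium-catalysed intramolecular crossed aldehyde–ketone benzoin cyclisation to six-membered tertiary α-ketols; new here are a vinylogous-formate enal as the acyl-anion donor and a 1,2-diketone as the acceptor. Ring A closes in the 6-exo-trig mode, C6 onto C7 with the C7=O bond outside the forming ring. The C7 stereocentre is set under catalyst control: the aminoindane wall shields one face of the hydroxy-enamine and its OH hydrogen-bonds to the ketone oxygen, so that C6 should add to the Re face of C7 (O > C8 > CH3), which corresponds to R. Three selectivities are needed: C7 over C8 (C8 is a vinylogous ester carbonyl deactivated by O2 through C1=C8a and would close a strained five-membered ring, while C7 is activated by the adjacent C8=O); acyl-anion over homoenolate reactivity (the homoenolate form would put the negative charge on C4a inside ring B as an eight-π-electron 4H-pyranyl anion, and C4a has no electrophile within reach); and the cisoid geometry at C4a=C5 (the push–pull alkene should equilibrate through its pyrylium enolate form, so the unreactive isomer drains into the reactive one).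

Step 5
Reactants: 9 (7R)-7-hydroxy-3,7-dimethyl-6H-isochromene-6,8(7H)-dione; 10 (9Z,12Z)-octadeca-9,12-dienoyl chloride
Product: 11 (7R)-3,7-dimethyl-6,8-dioxo-7,8-dihydro-6H-isochromen-7-yl (9Z,12Z)-octadeca-9,12-dienoate (CNP0143332.1)
Conditions: 10 (1.5 equiv), DMAP (0.2 equiv), Et3N (2 equiv), CH2Cl2, 0 °C → rt, argon, dark
Reagents that add atoms: none
Why: DMAP-catalysed acylation of the tertiary α-ketol hydroxyl with the acid chloride should give the ester without touching the C7–O bond, so the R configuration is retained, and the skipped Z,Z-diene is not exposed to acid, radical or metal conditions.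

**Compound list**

1 | allomaltol (5-hydroxy-2-methyl-4H-pyran-4-one) | CC1=CC(=O)C(O)=CO1 | starting material
2 | 6-methyl-4-oxo-4H-pyran-3-yl trifluoromethanesulfonate | CC1=CC(=O)C(OS(=O)(=O)C(F)(F)F)=CO1 | intermediate
3 | (1,3-dioxolan-2-ylmethyl)magnesium bromide (THF solution) | Br[Mg]CC1OCCO1 | starting material
4 | racemic 4-(1,3-dioxolan-2-ylmethyl)-4-hydroxy-6-methyl-4H-pyran-3-yl trifluoromethanesulfonate | CC1=CC(O)(CC2OCCO2)C(OS(=O)(=O)C(F)(F)F)=CO1 | intermediate (not isolated)
5 | (4Z)-6-methyl-4-(2-oxoethylidene)-4H-pyran-3-yl trifluoromethanesulfonate | O=C/C=C1\C(OS(=O)(=O)C(F)(F)F)=COC(C)=C1 | intermediate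
6 | tributyl(1-ethoxyvinyl)stannane | CCCC[Sn](CCCC)(CCCC)C(=C)OCC | starting material
7 | 2-ethoxy-1-[(4Z)-6-methyl-4-(2-oxoethylidene)-4H-pyran-3-yl]prop-2-en-1-one | O=C/C=C1\C(C(=O)C(=C)OCC)=COC(C)=C1 | intermediate (not isolated)
8 | 1-[(4Z)-6-methyl-4-(2-oxoethylidene)-4H-pyran-3-yl]propane-1,2-dione | O=C/C=C1\C(C(=O)C(C)=O)=COC(C)=C1 | intermediate
9 | (7R)-7-hydroxy-3,7-dimethyl-6H-isochromene-6,8(7H)-dione | O[C@]1(C)C(=O)C=C2C=C(C)OC=C2C1=O | intermediate
10 | (9Z,12Z)-octadeca-9,12-dienoyl chloride (linoleoyl chloride) | CCCCC/C=C\C/C=C\CCCCCCCC(=O)Cl | starting material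
11 | (7R)-3,7-dimethyl-6,8-dioxo-7,8-dihydro-6H-isochromen-7-yl (9Z,12Z)-octadeca-9,12-dienoate | CCCCC/C=C\C/C=C\CCCCCCCC(=O)O[C@]1(C)C(=O)C=C2C=C(C)OC=C2C1=O | target

**Step count and risks**

Total steps: 5. Longest linear sequence: 5 steps (1 → 2 → 5 → 8 → 9 → 11).

Steps most likely to fail:

Step 4 (bears the label). The carbene may fail to engage the weakly electrophilic vinylogous formyl group, may be consumed by addition to the diketone or to C1, or may give poor facial selectivity at C7. The fallback sets out from 8 and returns at 9, and moves the umpolung from the aldehyde to the diketone. Treatment of 8 with SmI2 (THF, −78 °C) should reduce the 1,2-diketone first, and an intramolecular pinacol-type reductive coupling of C7 with the C6 aldehyde should give racemic 6,7-dihydroxy-3,7-dimethyl-6,7-dihydro-8H-isochromen-8-one F1. Oxidation of the allylic C6 alcohol with MnO2 (CH2Cl2, rt) should give racemic 7-hydroxy-3,7-dimethyl-6H-isochromene-6,8(7H)-dione F2. Preparative chromatography on a chiral stationary phase then delivers 9.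

Step 2. The organometallic reagent may cleave the S–O bond of the triflate or add in conjugate fashion at the unsubstituted ring position next to oxygen, and water may open the ring at the pyrylium stage. The fallback sets out from 1 and returns at 5, and introduces the triflate only after the carbon chain. Silylation of 1 (triisopropylsilyl chloride, imidazole, DMF) should give 2-methyl-5-[tri(propan-2-yl)silyloxy]-4H-pyran-4-one F3. Addition of the organocerium reagent from 3 should give the racemic carbinol 4-(1,3-dioxolan-2-ylmethyl)-6-methyl-3-[tri(propan-2-yl)silyloxy]-4H-pyran-4-ol F4. Buffered acid (pyridinium p-toluenesulfonate, wet acetone) should convert it to (2Z)-2-{2-methyl-5-[tri(propan-2-yl)silyloxy]-4H-pyran-4-ylidene}acetaldehyde F5. Fluoride-induced desilylation with trapping of the enolate (CsF, N-phenylbis(trifluoromethanesulfonimide), MeCN, rt) gives 5.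

Step 3. Transmetalation may outrun CO insertion, so that direct coupling gives the acetyl instead of the pyruvoyl side chain, or oxidative addition to the electron-rich enol triflate may be slow. The fallback sets out from 5 and returns at 8, and builds the diketone by oxidation of an alkyne instead of by carbonylation. Sonogashira coupling with propyne (PdCl2(PPh3)2, CuI, Et3N, THF, rt) should give (2Z)-2-[2-methyl-5-(prop-1-yn-1-yl)-4H-pyran-4-ylidene]acetaldehyde F6. A Wacker-type dioxygenation of the internal alkyne (PdBr2 5 mol%, CuBr2 10 mol%, O2, dioxane–water, 60 °C) then gives 8.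

**Further compounds**

F1 | step 4 | racemic 6,7-dihydroxy-3,7-dimethyl-6,7-dihydro-8H-isochromen-8-one | OC1C=C2C=C(C)OC=C2C(=O)C1(C)O
F2 | step 4 | racemic 7-hydroxy-3,7-dimethyl-6H-isochromene-6,8(7H)-dione | OC1(C)C(=O)C=C2C=C(C)OC=C2C1=O
F3 | step 2 | 2-methyl-5-[tri(propan-2-yl)silyloxy]-4H-pyran-4-one | CC1=CC(=O)C(O[Si](C(C)C)(C(C)C)C(C)C)=CO1
F4 | step 2 | racemic 4-(1,3-dioxolan-2-ylmethyl)-6-methyl-3-[tri(propan-2-yl)silyloxy]-4H-pyran-4-ol | CC1=CC(O)(CC2OCCO2)C(O[Si](C(C)C)(C(C)C)C(C)C)=CO1
F5 | step 2 | (2Z)-2-{2-methyl-5-[tri(propan-2-yl)silyloxy]-4H-pyran-4-ylidene}acetaldehyde | O=C/C=C1\C(O[Si](C(C)C)(C(C)C)C(C)C)=COC(C)=C1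
F6 | step 3 | (2Z)-2-[2-methyl-5-(prop-1-yn-1-yl)-4H-pyran-4-ylidene]acetaldehyde | O=C/C=C1\C(C#CC)=COC(C)=C1
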